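**Strategy.** The key step exploits the fact that ring A (C1, C2, C3, C4, C9, C10; C1 bears the ester, C2 the hydroxyl) and ring B (C4 to C9; C6 carbonyl, C7 enol carbon, C9 quaternary) share the C4–C9 bond and can each hold an alkene beside it, C1=C2 and C4=C5. Cutting both alkenes leads to an acyclic tetraene whose C9/C10 methyl pair is already set by an enantioselective Ireland–Claisen rearrangement and whose C6 and C7 already carry oxygen. One ruthenium-catalysed double ring-closing metathesis builds both six-membered rings. Diol oxidation, epoxidation of C1=C2 anti to the methyl groups and trans-diaxial opening at C1 by the side-chain acid complete the target.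

Key step: step 13

Numbering used below: C1 ester carbinol, C2 carbinol, C3 CH2, C4=C5 ring alkene, C6 C=O, C7 C–OH, C8 =CH, C9 quaternary C–CH3, C10 CH–CH3.

Assumption 1: the bromoborane controller of step 7 is (4R,5R)-2-bromo-1,3-bis{[3,5-bis(trifluoromethyl)phenyl]sulfonyl}-4,5-diphenyl-1,3,2-diazaborolidine, written "(R,R)-bromoborane"; it is taken to favour the chair leading to the (2R,3R) acid 12, and if a trial run shows the opposite sense its equally accessible (S,S) enantiomer is used unchanged.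

Assumption 2: compounds 2 and 18 are taken to be catalogue compounds.

Step 1
Reactants: 1 ethyl pent-4-enoate; 2 3-[(tert-butyldimethylsilyl)oxy]propanal
Product: 3 ethyl 5-[(tert-butyldimethylsilyl)oxy]-3-hydroxy-2-(prop-2-en-1-yl)pentanoate (syn and anti racemates, used as the mixture)
Conditions: LiN(iPr)2, THF, −78 °C; then 2, −78 °C
Reagents that add atoms: none
Why: Directed aldol addition of the preformed lithium ester enolate to the aldehyde is fast at −78 °C, and the two stereocentres it creates need no control because steps 2 and 3 erase both.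

Step 2
Reactants: 3 ethyl 5-[(tert-butyldimethylsilyl)oxy]-3-hydroxy-2-(prop-2-en-1-yl)pentanoate
Product: 4 ethyl 5-[(tert-butyldimethylsilyl)oxy]-3-oxo-2-(prop-2-en-1-yl)pentanoate (racemic at the enolisable C2)
Conditions: Dess–Martin periodinane, CH2Cl2, 23 °C
Reagents that add atoms: none
Why: Dess–Martin oxidation converts the β-hydroxy ester into the β-keto ester under near-neutral conditions that spare the silyl ether and the terminal alkene.

Step 3
Reactants: 4 ethyl 5-[(tert-butyldimethylsilyl)oxy]-3-oxo-2-(prop-2-en-1-yl)pentanoate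
Product: 5 ethyl (2Z)-5-[(tert-butyldimethylsilyl)oxy]-2-(prop-2-en-1-yl)-3-{[(trifluoromethyl)sulfonyl]oxy}pent-2-enoate
Conditions: NaH, Et2O, 0 °C; then Tf2O, −78 to 0 °C
Reagents that add atoms: trifluoromethanesulfonic anhydride, O=S(=O)(OS(=O)(=O)C(F)(F)F)C(F)(F)F
Why: O-Triflation of the sodium-chelated enolate of a 2-substituted β-keto ester places the triflate cis to the ester (Z), which decides the geometry of the later tetrasubstituted alkene.

Step 4
Reactants: 5 ethyl (2Z)-5-[(tert-butyldimethylsilyl)oxy]-2-(prop-2-en-1-yl)-3-{[(trifluoromethyl)sulfonyl]oxy}pent-2-enoate; 6 methylmagnesium bromide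
Product: 7 ethyl (2E)-5-[(tert-butyldimethylsilyl)oxy]-3-methyl-2-(prop-2-en-1-yl)pent-2-enoate
Conditions: Fe(acac)3 (5 mol %), THF/NMP, −30 °C
Reagents that add atoms: none
Why: Iron-catalysed cross-coupling of a β-keto-ester enol triflate with a methyl Grignard reagent is faster than carbonyl addition at −30 °C and keeps the alkene geometry, so the new methyl group sits cis to the ester.

Step 5
Reactants: 7 ethyl (2E)-5-[(tert-butyldimethylsilyl)oxy]-3-methyl-2-(prop-2-en-1-yl)pent-2-enoate
Product: 8 (2E)-5-[(tert-butyldimethylsilyl)oxy]-3-methyl-2-(prop-2-en-1-yl)pent-2-en-1-ol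
Conditions: iBu2AlH (2.5 equiv), CH2Cl2, −78 °C
Reagents that add atoms: none
Why: 1,2-Reduction of the conjugated ester with iBu2AlH gives the allylic alcohol without touching the alkene geometry, the silyl ether or the allyl group.

Step 6
Reactants: 8 (2E)-5-[(tert-butyldimethylsilyl)oxy]-3-methyl-2-(prop-2-en-1-yl)pent-2-en-1-ol; 9 propionyl chloride
Product: 10 (2E)-5-[(tert-butyldimethylsilyl)oxy]-3-methyl-2-(prop-2-en-1-yl)pent-2-en-1-yl propanoate
Conditions: pyridine, DMAP (cat.), CH2Cl2, 0 °C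
Reagents that add atoms: none
Why: Acylation of a primary allylic alcohol with an acid chloride under nucleophilic catalysis is routine and leaves the alkene geometry intact.

Step 7
Reactants: 10 (2E)-5-[(tert-butyldimethylsilyl)oxy]-3-methyl-2-(prop-2-en-1-yl)pent-2-en-1-yl propanoate
Product: 12 (2R,3R)-3-{2-[(tert-butyldimethylsilyl)oxy]ethyl}-2,3-dimethyl-4-methylidenehept-6-enoic acid, via boron enolate 11 (not isolated)
Conditions: (R,R)-bromoborane (1.3 equiv), iPr2NEt, CH2Cl2, −78 °C; then 23 °C, 48 h; aqueous work-up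
Reagents that add atoms: none
Why: Enantioselective Ireland–Claisen rearrangement, in which soft enolisation with the bromoborane and iPr2NEt in CH2Cl2 gives the Z(O) boron enolate (methyl cis to O–B) that rearranges through a chair with the enolate methyl equatorial and the alkene methyl axial, so C10 and C9 (C2 and C3 of the acid) form in the like (2R,3R) sense with the face chosen by the C2-symmetric controller.

Step 8
Reactants: 12 (2R,3R)-3-{2-[(tert-butyldimethylsilyl)oxy]ethyl}-2,3-dimethyl-4-methylidenehept-6-enoic acid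
Product: 13 (2R,3R)-3-{2-[(tert-butyldimethylsilyl)oxy]ethyl}-2,3-dimethyl-4-methylidenehept-6-en-1-ol
Conditions: LiAlH4, Et2O, 0 to 23 °C
Reagents that add atoms: none
Why: Hydride reduction of the carboxylic acid with LiAlH4 gives the primary alcohol without epimerising the α-centre, while isolated alkenes and the silyl ether are inert.

Step 9
Reactants: 13 (2R,3R)-3-{2-[(tert-butyldimethylsilyl)oxy]ethyl}-2,3-dimethyl-4-methylidenehept-6-en-1-ol
Product: 15 tert-butyl{2-[(3S,4R)-3,4-dimethyl-5-methylideneocta-1,7-dien-4-yl]ethoxy}dimethylsilane, via aldehyde 14 (not isolated)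
Conditions: (COCl)2, DMSO, CH2Cl2, −78 °C; Et3N; then Ph3P=CH2 (from Ph3PCH3Br, KN(SiMe3)2, THF), −78 to 23 °C
Reagents that add atoms: methyltriphenylphosphonium bromide, C[P+](c1ccccc1)(c1ccccc1)c1ccccc1.[Br-]
Why: Swern oxidation followed by Wittig methylenation in the same flask installs the C1 vinyl group without isolating the epimerisable α-methyl aldehyde, so the C10 configuration is carried through unchanged.

Step 10
Reactants: 15 tert-butyl{2-[(3S,4R)-3,4-dimethyl-5-methylideneocta-1,7-dien-4-yl]ethoxy}dimethylsilane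
Product: 16 (3R)-3-[(2S)-but-3-en-2-yl]-3-methyl-4-methylidenehept-6-en-1-ol
Conditions: Bu4NF, THF, 23 °C
Reagents that add atoms: none
Why: Fluoride-mediated desilylation frees the primary alcohol, and nothing else in the triene responds to Bu4NF.

Step 11
Reactants: 16 (3R)-3-[(2S)-but-3-en-2-yl]-3-methyl-4-methylidenehept-6-en-1-ol
Product: 17 (3R)-3-[(2S)-but-3-en-2-yl]-3-methyl-4-methylidenehept-6-enal
Conditions: Dess–Martin periodinane, CH2Cl2, 0 to 23 °C
Reagents that add atoms: none
Why: Dess–Martin oxidation gives the C7 aldehyde under mild conditions that neither isomerise the neighbouring 1,4-diene nor trigger a carbonyl-ene reaction.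

Step 12
Reactants: 17 (3R)-3-[(2S)-but-3-en-2-yl]-3-methyl-4-methylidenehept-6-enal; 18 3-(methoxymethoxy)prop-1-ene
Product: 20 (3R,4R,6R)-6-[(2S)-but-3-en-2-yl]-3-(methoxymethoxy)-6-methyl-7-methylidenedeca-1,9-dien-4-ol, via allylborane 19 (not isolated)
Conditions: 18, s-BuLi, THF, −78 °C; (−)-Ipc2BOMe; BF3·OEt2; 17, −78 °C; NaOH, H2O2, 0 to 23 °C
Reagents that add atoms: none
Why: Reagent-controlled γ-alkoxyallylboration through a closed chair transition state adds C5 and C6 with the C6 oxygen in place and should give the syn 3,4-dioxygenated unit (expected 3R,4R from the isopinocampheyl groups), two temporary centres that step 15 oxidises away.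

Step 13
Reactants: 20 (3R,4R,6R)-6-[(2S)-but-3-en-2-yl]-3-(methoxymethoxy)-6-methyl-7-methylidenedeca-1,9-dien-4-ol
Product: 22 (2R,3R,8S,8aR)-3-(methoxymethoxy)-8,8a-dimethyl-1,2,3,5,8,8a-hexahydronaphthalen-2-ol, via monocyclic triene 21 (not isolated)
Conditions: second-generation Grubbs catalyst RuCl2(=CHPh)(PCy3)(H2IMes) (10 mol %), 1,4-benzoquinone (10 mol %), toluene (0.005 M), 80 °C, argon sparge
Reagents that add atoms: none
Why: Olefin metathesis by repeated [2+2] cycloaddition and cycloreversion at a ruthenium carbene: the carbene loads on the unhindered allyl terminus (C2) and closes ring A onto the C10 vinyl group (six-membered, C1=C2), then a carbene at the oxygen-flanked vinyl group (C5) closes ring B onto the now exocyclic C4 methylene (six-membered, trisubstituted C4=C5), each closure releasing ethylene. The nearest established chemistry is tandem ring-closing metathesis of open-chain tetraenes into fused bicyclic dienes, which tolerates a geminally disubstituted alkene partner when a cyclohexene results. No stereocentre is formed; the C9/C10 pair from step 7 and the temporary C6/C7 pair from step 12 are spectators. The selectivity needed is the pairing of four alkenes, since C1 with C5 would give a seven-membered ring and C2 with C5 an eight-membered ring; the substrate secures it kinetically because the C5 vinyl group, flanked by the allylic methoxymethyl ether, is the slowest to load, so ring A closes first and only the six-membered closure then remains for C5. Carrying C7 as a carbinol avoids an isomerisation-prone allyl ketone, and the C6 oxygen installed before cyclisation makes a later C–H oxidation next to the doubly allylic C3 unnecessary.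

Step 14
Reactants: 22 (2R,3R,8S,8aR)-3-(methoxymethoxy)-8,8a-dimethyl-1,2,3,5,8,8a-hexahydronaphthalen-2-ol
Product: 23 (2R,3R,8S,8aR)-8,8a-dimethyl-1,2,3,5,8,8a-hexahydronaphthalene-2,3-diol
Conditions: ZnBr2, n-PrSH, CH2Cl2, 0 °C
Reagents that add atoms: none
Why: Lewis-acid/thiol acetal cleavage breaks the methoxymethyl group at its O–CH2–O carbon within minutes, so the allylic C6–O bond is not ionised and both ring alkenes stay in place.

Step 15
Reactants: 23 (2R,3R,8S,8aR)-8,8a-dimethyl-1,2,3,5,8,8a-hexahydronaphthalene-2,3-diol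
Product: 25 (4aS,5S)-3-hydroxy-4a,5-dimethyl-5,8-dihydronaphthalen-2(4aH)-one, via diketone 24 (not isolated)
Conditions: (COCl)2, DMSO, CH2Cl2, −78 °C; Et3N, −78 to 0 °C
Reagents that add atoms: none
Why: Double Swern oxidation gives the 6,7-dione, which enolises towards C8 (its only α-hydrogens) to the cross-conjugated diosphenol, and the cold amine treatment should not draw the skipped C1=C2 alkene into conjugation.

Step 16
Reactants: 25 (4aS,5S)-3-hydroxy-4a,5-dimethyl-5,8-dihydronaphthalen-2(4aH)-one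
Product: 26 (4aS,5S)-3-[(tert-butyldimethylsilyl)oxy]-4a,5-dimethyl-5,8-dihydronaphthalen-2(4aH)-one
Conditions: TBSCl, imidazole, DMF, 0 to 23 °C
Reagents that add atoms: tert-butyldimethylsilyl chloride, CC(C)(C)[Si](C)(C)Cl
Why: O-Silylation of the acidic enol hydroxyl masks the diosphenol against the peracid of the next step.

Step 17
Reactants: 26 (4aS,5S)-3-[(tert-butyldimethylsilyl)oxy]-4a,5-dimethyl-5,8-dihydronaphthalen-2(4aH)-one
Product: 27 (4aS,5R,6S,7R)-3-[(tert-butyldimethylsilyl)oxy]-6,7-epoxy-4a,5-dimethyl-5,6,7,8-tetrahydronaphthalen-2(4aH)-one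
Conditions: mCPBA, NaHCO3, CH2Cl2, 0 °C
Reagents that add atoms: 3-chloroperbenzoic acid, OOC(=O)c1cccc(Cl)c1
Why: Prilezhaev epoxidation takes the isolated cis-disubstituted C1=C2 alkene in preference to the two electron-poor dienone alkenes, and the peracid approaches ring A anti to the axial C9 methyl group, placing the oxirane on the face opposite both methyl groups (C1 S, C2 R).

Step 18
Reactants: 28 (S)-2-methylbutan-1-ol; 29 triethyl 4-phosphonocrotonate
Product: 31 ethyl (2E,4E,6S)-6-methylocta-2,4-dienoate, via aldehyde 30 (not isolated)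
Conditions: (COCl)2, DMSO, CH2Cl2, −78 °C; Et3N; then 29, LiN(SiMe3)2, THF, −78 to 0 °C
Reagents that add atoms: none
Why: Swern oxidation and Horner–Wadsworth–Emmons olefination in one flask avoid isolating the volatile, racemisation-prone α-branched aldehyde, and the stabilised phosphonate anion should give the (2E,4E)-dienoate with the chiral-pool centre unchanged.

Step 19
Reactants: 31 ethyl (2E,4E,6S)-6-methylocta-2,4-dienoate
Product: 32 (2E,4E,6S)-6-methylocta-2,4-dienoic acid
Conditions: LiOH, THF/MeOH/H2O, 23 °C; then HCl (aq.)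
Reagents that add atoms: lithium hydroxide, [Li+].[OH-]
Why: Saponification of the ethyl ester leaves the diene geometry and the remote allylic stereocentre untouched.

Step 20
Reactants: 27 (4aS,5R,6S,7R)-3-[(tert-butyldimethylsilyl)oxy]-6,7-epoxy-4a,5-dimethyl-5,6,7,8-tetrahydronaphthalen-2(4aH)-one; 32 (2E,4E,6S)-6-methylocta-2,4-dienoic acid
Product: 33 (1R,2R,3R,8aS)-7-[(tert-butyldimethylsilyl)oxy]-3-hydroxy-1,8a-dimethyl-6-oxo-1,2,3,4,6,8a-hexahydronaphthalen-2-yl (2E,4E,6S)-6-methylocta-2,4-dienoate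
Conditions: 32 (5 equiv), iPr2NEt (0.5 equiv), toluene, 80 °C
Reagents that add atoms: none
Why: Addition of a carboxylic acid to an epoxide under carboxylate/acid catalysis follows the Fürst–Plattner rule: fusion to the flat dienone ring B holds the C9 methyl axial on ring A, so the only trans-diaxial opening is attack at C1 anti to the oxirane oxygen with inversion, leaving the C2 hydroxyl on the opposite face (C1 R, C2 R).

Step 21
Reactants: 33 (1R,2R,3R,8aS)-7-[(tert-butyldimethylsilyl)oxy]-3-hydroxy-1,8a-dimethyl-6-oxo-1,2,3,4,6,8a-hexahydronaphthalen-2-yl (2E,4E,6S)-6-methylocta-2,4-dienoate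
Product: 34 Septeremophilane G, (1R,2R,3R,8aS)-3,7-dihydroxy-1,8a-dimethyl-6-oxo-1,2,3,4,6,8a-hexahydronaphthalen-2-yl (2E,4E,6S)-6-methylocta-2,4-dienoate
Conditions: HF·pyridine, THF, 0 °C
Reagents that add atoms: none
Why: Fluoride-mediated desilylation under mildly acidic conditions frees the diosphenol without acyl migration, ester cleavage or elimination of the C2 hydroxyl.

**Compound list**

1 | ethyl pent-4-enoate | CCOC(=O)CCC=C | starting material
2 | 3-[(tert-butyldimethylsilyl)oxy]propanal | O=CCCO[Si](C)(C)C(C)(C)C | starting material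
3 | ethyl 5-[(tert-butyldimethylsilyl)oxy]-3-hydroxy-2-(prop-2-en-1-yl)pentanoate (syn and anti racemates) | CCOC(=O)C(CC=C)C(O)CCO[Si](C)(C)C(C)(C)C | intermediate
4 | ethyl 5-[(tert-butyldimethylsilyl)oxy]-3-oxo-2-(prop-2-en-1-yl)pentanoate (racemic) | CCOC(=O)C(CC=C)C(=O)CCO[Si](C)(C)C(C)(C)C | intermediate
5 | ethyl (2Z)-5-[(tert-butyldimethylsilyl)oxy]-2-(prop-2-en-1-yl)-3-{[(trifluoromethyl)sulfonyl]oxy}pent-2-enoate | CCOC(=O)/C(CC=C)=C(\OS(=O)(=O)C(F)(F)F)CCO[Si](C)(C)C(C)(C)C | intermediate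
6 | methylmagnesium bromide | C[Mg]Br | starting material
7 | ethyl (2E)-5-[(tert-butyldimethylsilyl)oxy]-3-methyl-2-(prop-2-en-1-yl)pent-2-enoate | CCOC(=O)/C(CC=C)=C(\C)CCO[Si](C)(C)C(C)(C)C | intermediate
8 | (2E)-5-[(tert-butyldimethylsilyl)oxy]-3-methyl-2-(prop-2-en-1-yl)pent-2-en-1-ol | OC/C(CC=C)=C(\C)CCO[Si](C)(C)C(C)(C)C | intermediate
9 | propionyl chloride | CCC(=O)Cl | starting material
10 | (2E)-5-[(tert-butyldimethylsilyl)oxy]-3-methyl-2-(prop-2-en-1-yl)pent-2-en-1-yl propanoate | CCC(=O)OC/C(CC=C)=C(\C)CCO[Si](C)(C)C(C)(C)C | intermediate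
11 | Z(O) boron enolate of 10 carrying the (4R,5R)-diazaborolidine | C/C=C(\OB1N(S(=O)(=O)c2cc(cc(c2)C(F)(F)F)C(F)(F)F)[C@H](c2ccccc2)[C@@H](c2ccccc2)N1S(=O)(=O)c1cc(cc(c1)C(F)(F)F)C(F)(F)F)OC/C(CC=C)=C(\C)CCO[Si](C)(C)C(C)(C)C | intermediate (not isolated)
12 | (2R,3R)-3-{2-[(tert-butyldimethylsilyl)oxy]ethyl}-2,3-dimethyl-4-methylidenehept-6-enoic acid | C=CCC(=C)[C@](C)(CCO[Si](C)(C)C(C)(C)C)[C@@H](C)C(=O)O | intermediate
13 | (2R,3R)-3-{2-[(tert-butyldimethylsilyl)oxy]ethyl}-2,3-dimethyl-4-methylidenehept-6-en-1-ol | C=CCC(=C)[C@](C)(CCO[Si](C)(C)C(C)(C)C)[C@@H](C)CO | intermediate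
14 | (2R,3R)-3-{2-[(tert-butyldimethylsilyl)oxy]ethyl}-2,3-dimethyl-4-methylidenehept-6-enal | C=CCC(=C)[C@](C)(CCO[Si](C)(C)C(C)(C)C)[C@@H](C)C=O | intermediate (not isolated)
15 | tert-butyl{2-[(3S,4R)-3,4-dimethyl-5-methylideneocta-1,7-dien-4-yl]ethoxy}dimethylsilane | C=CCC(=C)[C@](C)(CCO[Si](C)(C)C(C)(C)C)[C@@H](C)C=C | intermediate
16 | (3R)-3-[(2S)-but-3-en-2-yl]-3-methyl-4-methylidenehept-6-en-1-ol | C=CCC(=C)[C@](C)(CCO)[C@@H](C)C=C | intermediate
17 | (3R)-3-[(2S)-but-3-en-2-yl]-3-methyl-4-methylidenehept-6-enal | C=CCC(=C)[C@](C)(CC=O)[C@@H](C)C=C | intermediate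
18 | 3-(methoxymethoxy)prop-1-ene | C=CCOCOC | starting material
19 | [(2Z)-3-(methoxymethoxy)prop-2-en-1-yl]bis[(1R,2S,3R,5R)-2,6,6-trimethylbicyclo[3.1.1]heptan-3-yl]borane | C[C@H]1[C@@H](C[C@@H]2C[C@H]1C2(C)C)B(C/C=C\OCOC)[C@@H]1C[C@@H]2C[C@H]([C@H]1C)C2(C)C | intermediate (not isolated)
20 | (3R,4R,6R)-6-[(2S)-but-3-en-2-yl]-3-(methoxymethoxy)-6-methyl-7-methylidenedeca-1,9-dien-4-ol | C=CCC(=C)[C@](C)(C[C@@H](O)[C@@H](C=C)OCOC)[C@@H](C)C=C | intermediate (key-step precursor)
21 | (2R,3R)-1-[(1R,2S)-1,2-dimethyl-6-methylidenecyclohex-3-en-1-yl]-3-(methoxymethoxy)pent-4-en-2-ol | C=C1CC=C[C@H](C)[C@@]1(C)C[C@@H](O)[C@@H](C=C)OCOC | intermediate (not isolated)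
22 | (2R,3R,8S,8aR)-3-(methoxymethoxy)-8,8a-dimethyl-1,2,3,5,8,8a-hexahydronaphthalen-2-ol | C1=CCC2=C[C@@H](OCOC)[C@H](O)C[C@]2(C)[C@H]1C | intermediate (key-step product)
23 | (2R,3R,8S,8aR)-8,8a-dimethyl-1,2,3,5,8,8a-hexahydronaphthalene-2,3-diol | C1=CCC2=C[C@@H](O)[C@H](O)C[C@]2(C)[C@H]1C | intermediate
24 | (4aR,5S)-4a,5-dimethyl-4,4a,5,8-tetrahydronaphthalene-2,3-dione | C1=CCC2=CC(=O)C(=O)C[C@]2(C)[C@H]1C | intermediate (not isolated)
25 | (4aS,5S)-3-hydroxy-4a,5-dimethyl-5,8-dihydronaphthalen-2(4aH)-one | C1=CCC2=CC(=O)C(O)=C[C@]2(C)[C@H]1C | intermediate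
26 | (4aS,5S)-3-[(tert-butyldimethylsilyl)oxy]-4a,5-dimethyl-5,8-dihydronaphthalen-2(4aH)-one | C1=CCC2=CC(=O)C(O[Si](C)(C)C(C)(C)C)=C[C@]2(C)[C@H]1C | intermediate
27 | (4aS,5R,6S,7R)-3-[(tert-butyldimethylsilyl)oxy]-6,7-epoxy-4a,5-dimethyl-5,6,7,8-tetrahydronaphthalen-2(4aH)-one (oxirane anti to both methyl groups) | C[C@H]1[C@@H]2O[C@@H]2CC2=CC(=O)C(O[Si](C)(C)C(C)(C)C)=C[C@]12C | intermediate
28 | (S)-2-methylbutan-1-ol | CC[C@H](C)CO | starting material
29 | triethyl 4-phosphonocrotonate, ethyl (2E)-4-(diethoxyphosphoryl)but-2-enoate | CCOC(=O)/C=C/CP(=O)(OCC)OCC | starting material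
30 | (S)-2-methylbutanal | CC[C@H](C)C=O | intermediate (not isolated)
31 | ethyl (2E,4E,6S)-6-methylocta-2,4-dienoate | CC[C@H](C)/C=C/C=C/C(=O)OCC | intermediate
32 | (2E,4E,6S)-6-methylocta-2,4-dienoic acid | CC[C@H](C)/C=C/C=C/C(=O)O | intermediate
33 | (1R,2R,3R,8aS)-7-[(tert-butyldimethylsilyl)oxy]-3-hydroxy-1,8a-dimethyl-6-oxo-1,2,3,4,6,8a-hexahydronaphthalen-2-yl (2E,4E,6S)-6-methylocta-2,4-dienoate | CC[C@H](C)/C=C/C=C/C(=O)O[C@H]1[C@H](O)CC2=CC(=O)C(O[Si](C)(C)C(C)(C)C)=C[C@]2(C)[C@H]1C | intermediate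
34 | Septeremophilane G, (1R,2R,3R,8aS)-3,7-dihydroxy-1,8a-dimethyl-6-oxo-1,2,3,4,6,8a-hexahydronaphthalen-2-yl (2E,4E,6S)-6-methylocta-2,4-dienoate | CC[C@H](C)/C=C/C=C/C(=O)O[C@H]1[C@H](O)CC2=CC(=O)C(O)=C[C@]2(C)[C@H]1C | target

**Step count.** Total: 21 steps. Longest linear sequence: 19 steps (steps 1–17, 20 and 21); the side-chain acid 32 takes 2 steps (18 and 19).

**Steps most likely to fail**

1. Step 13 (key step). The second closure onto the hindered C4 methylene may stall after ring A has formed, leaving the C5 vinyl group to oligomerise or the catalyst to decay. The fallback runs the two closures separately and changes the metal for the hard one. Setting out from 20, silylation (Et3SiCl, imidazole, CH2Cl2) would give the triethylsilyl ether of the tetraene F1. The first-generation Grubbs catalyst RuCl2(=CHPh)(PCy3)2 (CH2Cl2, 40 °C), which does not engage 1,1-disubstituted alkenes, should close ring A alone to the monocyclic triene silyl ether F2. The molybdenum imido alkylidene Mo(=CHCMe2Ph)(=N-2,6-iPr2C6H3)[OCMe(CF3)2]2 (benzene, 60 °C), which is suited to hindered trisubstituted ring closures and tolerates ethers, should then close ring B to the bicyclic bis-ether F3. HCl in MeOH would remove the silyl and methoxymethyl groups together and return to the route at 23.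

2. Step 20. The opening may be too slow at the hindered C1, may leak to attack at C2 through a twist-boat, or may be disturbed by early loss of the enol silyl group. The fallback makes the C1–O bond first and the ester bond afterwards. Setting out from 27, acid-catalysed hydrolysis (HClO4 cat., THF/H2O, 0 °C) should open the oxirane with water in the same trans-diaxial sense to the 1,2-diol F4. Et3SiCl/imidazole at −20 °C should silylate the less hindered C2 hydroxyl to give the mono-triethylsilyl ether F5. Yamaguchi esterification of the remaining C1 hydroxyl with 32 (2,4,6-trichlorobenzoyl chloride, Et3N; then DMAP, toluene) would give the bis-silylated ester F6. HF·pyridine would remove both silyl groups and arrive at 34.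

3. Step 7. The hindered boron enolate may rearrange sluggishly or with insufficient enantio- or diastereoselection. The fallback separates relative from absolute control. Setting out from 10, the silyl ketene acetal variant (LiN(iPr)2, THF/DMPU, Me3SiCl, −78 to 23 °C; Z(O) enolate, same chair) would give the racemic like-configured acid F7. Its pivaloyl mixed anhydride (pivaloyl chloride, Et3N) would acylate lithiated (S)-4-benzyloxazolidin-2-one to give two diastereomeric imides. The imide of the (2R,3R) acid F8 would be separated by chromatography from the discarded imide of the enantiomeric acid F9. Reductive cleavage of F8 (LiBH4, Et2O/MeOH) would rejoin the route at alcohol 13.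

**Further compounds**

F1 | step 13 | (3R,4R,6R)-6-[(2S)-but-3-en-2-yl]-3-(methoxymethoxy)-6-methyl-7-methylidene-4-[(triethylsilyl)oxy]deca-1,9-diene | C=CCC(=C)[C@](C)(C[C@@H](O[Si](CC)(CC)CC)[C@@H](C=C)OCOC)[C@@H](C)C=C
F2 | step 13 | triethyl{[(2R,3R)-1-[(1R,2S)-1,2-dimethyl-6-methylidenecyclohex-3-en-1-yl]-3-(methoxymethoxy)pent-4-en-2-yl]oxy}silane | C=C1CC=C[C@H](C)[C@@]1(C)C[C@@H](O[Si](CC)(CC)CC)[C@@H](C=C)OCOC
F3 | step 13 | (2R,3R,8S,8aR)-3-(methoxymethoxy)-8,8a-dimethyl-2-[(triethylsilyl)oxy]-1,2,3,5,8,8a-hexahydronaphthalene | C1=CCC2=C[C@@H](OCOC)[C@H](O[Si](CC)(CC)CC)C[C@]2(C)[C@H]1C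
F4 | step 20 | (4aS,5R,6R,7R)-3-[(tert-butyldimethylsilyl)oxy]-6,7-dihydroxy-4a,5-dimethyl-5,6,7,8-tetrahydronaphthalen-2(4aH)-one | O[C@H]1[C@H](O)CC2=CC(=O)C(O[Si](C)(C)C(C)(C)C)=C[C@]2(C)[C@H]1C
F5 | step 20 | (4aS,5R,6R,7R)-3-[(tert-butyldimethylsilyl)oxy]-6-hydroxy-4a,5-dimethyl-7-[(triethylsilyl)oxy]-5,6,7,8-tetrahydronaphthalen-2(4aH)-one | O[C@H]1[C@H](O[Si](CC)(CC)CC)CC2=CC(=O)C(O[Si](C)(C)C(C)(C)C)=C[C@]2(C)[C@H]1C
F6 | step 20 | (1R,2R,3R,8aS)-7-[(tert-butyldimethylsilyl)oxy]-1,8a-dimethyl-6-oxo-3-[(triethylsilyl)oxy]-1,2,3,4,6,8a-hexahydronaphthalen-2-yl (2E,4E,6S)-6-methylocta-2,4-dienoate | CC[C@H](C)/C=C/C=C/C(=O)O[C@H]1[C@H](O[Si](CC)(CC)CC)CC2=CC(=O)C(O[Si](C)(C)C(C)(C)C)=C[C@]2(C)[C@H]1C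
F7 | step 7 | racemic (2R*,3R*)-3-{2-[(tert-butyldimethylsilyl)oxy]ethyl}-2,3-dimethyl-4-methylidenehept-6-enoic acid (12 plus its enantiomer) | C=CCC(=C)[C@](C)(CCO[Si](C)(C)C(C)(C)C)[C@@H](C)C(=O)O.C=CCC(=C)[C@@](C)(CCO[Si](C)(C)C(C)(C)C)[C@H](C)C(=O)O
F8 | step 7 | (4S)-4-benzyl-3-[(2R,3R)-3-{2-[(tert-butyldimethylsilyl)oxy]ethyl}-2,3-dimethyl-4-methylidenehept-6-enoyl]-1,3-oxazolidin-2-one | C=CCC(=C)[C@](C)(CCO[Si](C)(C)C(C)(C)C)[C@@H](C)C(=O)N1[C@@H](Cc2ccccc2)COC1=O
F9 | step 7 | (4S)-4-benzyl-3-[(2S,3S)-3-{2-[(tert-butyldimethylsilyl)oxy]ethyl}-2,3-dimethyl-4-methylidenehept-6-enoyl]-1,3-oxazolidin-2-one (discarded diastereomer) | C=CCC(=C)[C@@](C)(CCO[Si](C)(C)C(C)(C)C)[C@H](C)C(=O)N1[C@@H](Cc2ccccc2)COC1=O
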